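**Why does target climb so slowly in these runs?** Something may be spending it as it forms. In birch between 6.00 h and 10.0 h, substrate falls 16 percentage points while target gains 3.3 points.

in all of them: gas phase 3.6 mM (held)

| charge | substrate | catalyst | remark | time |
|---|---|---|---|---|
| birch | 0.014 M | 0.60 mM | run made earlier |  |
| elm | 0.022 M | 0.60 mM | run made earlier |  |
| larch | 0.010 M | 0.30 mM | run made earlier |  |
| flask | 0.010 M | 0.60 mM |  | 12 h |

| run | time / h | target / % | substrate / % |
|---|---|---|---|
| birch | 1.33 | 0.9 | 98.8 |
| birch | 3.00 | 3.1 | 94.9 |
| birch | 6.00 | 7.2 | 83.5 |
| birch | 10.0 | 10.5 | 67.6 |
| elm | 0.833 | 0.6 | 100.3 |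
| elm | 2.00 | 1.8 | 98.0 |
| elm | 4.00 | 3.3 | 92.2 |
| elm | 10.0 | 4.8 | 73.1 |
| larch | 0.833 | 0.2 | 99.9 |
| larch | 2.00 | 1.0 | 98.7 |
| larch | 4.00 | 3.3 | 94.4 |
| larch | 10.0 | 9.2 | 76.7 |

(standard deviation of a reading: 0.3 percentage points)

- at the start none of the gas phase is in solution

- target at 12 h, in percent of the substrate charged
- the change that raises the amount of target at 12 h, in percent of the substrate charged most ("none" if none brings more than 2 percentage points) (summer / midnight / autumn / none)
- amount of target at 12 h, in percent of the substrate charged, after midnight

- summer: doubling the transfer coefficient of the gas phase, all else as stated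
- midnight: doubling the saturation concentration of gas phase, all else as stated
- autumn: doubling the amount of catalyst, all else as stated

**How do you put a number on the spending?** I assume that one substrate and one target vanish together, so target is lost at half the drop in substrate plus target. In birch that is 0.221 mM h⁻¹, with 1.24 mM of target present on average and 75.5% of the substrate left. I take the loss to go with target times substrate, so I carry h, the half-life of target against substrate (pseudo-first-order at fixed substrate), read from birch and scaled to this flask's charge: 4.12 h.

**But substrate falls. Does h hold?** No, it lengthens as substrate falls. As a stand-in for this flask's substrate I use birch's remaining fraction, which gives 5.45 h.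

**So what survives in this flask?** I take target in this flask to be on average about half of 12 h old, so I reckon that a share 46.6% remains.

**And how much is made?** Read from the same balance, birch had made about 3.00 mM by 10.0 h. This flask has less substrate but more hours, and I let these cancel. My estimate is 14.0%.

**Which change?** I take midnight to double the pull of the gas at every moment, so I choose it and, keeping the same surviving share, expect 28.0%.

The forecast gives 14.4% (12.5% to 16.5%), midnight as best and 27% after it (22% to 31%), on the ground of “slow gas uptake”.

The flask gives 15.5%. The best change is midnight, which gains 13 points and reaches 29.0%, against 7.3 points for summer and 5.3 points for autumn.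

    gas phase ⇌ dissolved gas, rate k1*(csat - [dissolved gas]) (kL = 0.00250 min⁻¹)
    substrate + dissolved gas + catalyst → catalyst + target (k = 850 L² mol⁻² min⁻¹)
    target ⇌ isomer of the product (K = 1.20, k = 3.80 × 10⁻⁴ min⁻¹)
    substrate + target → side product (k = 0.290 L mol⁻¹ min⁻¹)

The flask's target is held down in part by the pace of gas uptake and the passing of substrate + target into side product, acting together: the run without that passing gives 28.5%. With the flask's substrate at 12.0 h, h becomes 7.27 h, beside the simulated 7.0 h. In a neighbour flask with 1.5 × 10⁻⁴ M of catalyst and 80.9% of substrate left at the end, h is 5.09 h, so 44.2% should survive. That neighbour flask gives target 6.47%, isomer of the product 0.813% and side product 11.8%, of which half was target, so 49.1% survives.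

The earlier runs and the new flask come from a simulation for substances that don't exist, noise included.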